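The 1,4-dioxane ring is cut at C7'–C8' and C8'–O4. This excises the CH–C9' unit and leaves a five-membered 2-aryl-1,3-benzodioxole, the plain acetal of a catechol with a vanillin ester. The key step puts that carbon back as a chiral α-chloro imide enolate. Lewis-acid ionisation of the racemic acetal, C–C bond formation and phenoxide SN2 closure expand the dioxole to the dioxane and set C7' and C8' in one operation. The step exploits that C7' bears O3 and an aryl group, hence is a latent oxocarbenium carbon. It also exploits that the C5 methoxy group and the para side chain make O4, not O3, the leaving oxygen.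

Key step: step 4

Remark: lignan numbering is used throughout (C1–C9 cinnamaldehyde unit, C1'–C9' guaiacylpropane unit); O3 and O4 are the oxygens on C3 and C4, bonded to C7' and C8' in the target; Xc is the (R)-4-benzyl-oxazolidinone auxiliary.

Step 1
Reactants: 1 3,4-dihydroxy-5-methoxybenzaldehyde (5-hydroxyvanillin); 2 N-methoxy-N-methyl-2-(triphenyl-λ5-phosphanylidene)acetamide
Product: 3 (E)-3-(3,4-dihydroxy-5-methoxyphenyl)-N-methoxy-N-methylprop-2-enamide
Conditions: 2 (1.2 equiv), THF/toluene, 70 °C
Reagents that add atoms: none
Why: The Wittig olefination with an amide-stabilised ylide is E-selective and tolerates free phenols, and it installs the side chain at the aldehyde oxidation level as an acceptor para to O4.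

Step 2
Reactants: 3 catechol N-methoxy-N-methylamide; 4 4-formyl-2-methoxyphenyl 2-methylpropanoate (vanillin isobutyrate)
Product: 5 4-{4-methoxy-6-[(E)-3-[methoxy(methyl)amino]-3-oxoprop-1-enyl]-1,3-benzodioxol-2-yl}-2-methoxyphenyl 2-methylpropanoate (racemic at the acetal carbon C7')
Conditions: p-TsOH·H2O (5 mol %), toluene, reflux, Soxhlet with 4 Å molecular sieves
Reagents that add atoms: none
Why: Acid-catalysed dehydrative acetalisation of a catechol with an aromatic aldehyde closes the five-membered 1,3-dioxole; C7' forms as a racemate, which does not matter because step 4 erases it.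

Step 3
Reactants: 6 (R)-4-benzyl-1,3-oxazolidin-2-one; 7 chloroacetyl chloride
Product: 8 (R)-4-benzyl-3-(chloroacetyl)-1,3-oxazolidin-2-one
Conditions: n-BuLi, THF, −78 °C; then 7, −78 → 0 °C
Reagents that add atoms: none
Why: N-acylation of the lithiated oxazolidinone with an acid chloride is the standard loading of this auxiliary and leaves its stereocentre untouched.

Step 4
Reactants: 5 racemic 2-aryl-1,3-benzodioxole; 8 chloroacetyl imide
Product: 12 (4R)-4-benzyl-3-{[(2R,3S)-3-(4-isobutyryloxy-3-methoxyphenyl)-8-methoxy-6-[(E)-3-[methoxy(methyl)amino]-3-oxoprop-1-enyl]-2,3-dihydro-1,4-benzodioxin-2-yl]carbonyl}-1,3-oxazolidin-2-one (trans; 7'S and 8'R by CIP but the same spatial arrangement as the target), via chlorotitanium enolate 9 (not isolated), via oxocarbenium phenoxide 10 (not isolated), via ring-opened chlorophenol 11 (not isolated)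
Conditions: 8 (1.3 equiv), TiCl4, i-Pr2NEt, CH2Cl2, −78 °C; then 5, SnCl4 (2.5 equiv), −78 → −20 °C; aq. NH4Cl, solvent switch (crude 11); K2CO3, MeCN, 25 °C
Reagents that add atoms: titanium(IV) chloride, Cl[Ti](Cl)(Cl)Cl (its atoms appear only in intermediate 9, none in 12)
Why: Proposed new method: SnCl4, held in a five-membered chelate by O4 and the C5 methoxy oxygen, ionises the C7'–O4 bond of racemic 5 to the planar O3-aryl oxocarbenium ion 10 (the acetal stereocentre is erased, so both enantiomers converge), the chelated Z-enolate 9 adds to it through an open antiperiplanar transition state to form C7'–C8' (11), and the freed O4 phenoxide then displaces chloride, so that a CH–C(O)Xc unit ends up inserted into the acetal C–O bond and the 1,3-dioxole becomes the 1,4-dioxane. The closest known reaction types are the Lewis-acid-mediated addition of chiral chlorotitanium imide enolates to dialkyl acetals and the phenoxide/α-halo ester closure used for 1,4-benzodioxane-2-carboxylates, but neither has been applied to a catechol acetal or combined into a ring expansion. The only ring closed is the dioxane, by 6-exo-tet SN2 attack of O4 on C8'. C8' is controlled by the benzyl group of the (R)-auxiliary, which blocks one face of 9 and gives the (S)-chloride that the SN2 step inverts cleanly, and C7' by the anti preference of the open transition state, which after that inversion corresponds to the trans ring. The step needs cleavage of C7'–O4 rather than C7'–O3, secured by the chelate, by the acceptor para to O4 (better leaving phenoxide) and by O3 being the better donor, and it needs substitution to outrun E1cB loss of the O3 aryloxide, hence only a carbonate base. Any minor stereoisomer of 12 is a diastereomer because of the auxiliary and should be removable by chromatography before step 5.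

Step 5
Reactants: 12 ring-expanded imide
Product: 13 (7'S,8'S)-nocomtal
Conditions: LiAlH4 (4 equiv), THF, −78 → 0 °C; inverse quench into cold sat. aq. Rochelle salt
Reagents that add atoms: none
Why: In one hydride reduction the imide goes to the primary alcohol with release of the auxiliary, the aryl ester is cleaved, and the N-methoxy-N-methylamide stops at its chelated tetrahedral adduct, which gives the enal only on work-up (Weinreb aldehyde synthesis); no stereocentre is touched.

Compound list
1 | 3,4-dihydroxy-5-methoxybenzaldehyde (5-hydroxyvanillin) | COc1cc(C=O)cc(O)c1O | starting material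
2 | N-methoxy-N-methyl-2-(triphenyl-λ5-phosphanylidene)acetamide | CON(C)C(=O)C=P(c1ccccc1)(c1ccccc1)c1ccccc1 | starting material
3 | (E)-3-(3,4-dihydroxy-5-methoxyphenyl)-N-methoxy-N-methylprop-2-enamide | COc1cc(/C=C/C(=O)N(C)OC)cc(O)c1O | intermediate
4 | 4-formyl-2-methoxyphenyl 2-methylpropanoate (vanillin isobutyrate) | COc1cc(C=O)ccc1OC(=O)C(C)C | starting material
5 | racemic 2-aryl-1,3-benzodioxole (acetal of 3 and 4) | COc1cc(C2Oc3cc(/C=C/C(=O)N(C)OC)cc(OC)c3O2)ccc1OC(=O)C(C)C | intermediate
6 | (R)-4-benzyl-1,3-oxazolidin-2-one | O=C1N[C@H](Cc2ccccc2)CO1 | starting material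
7 | chloroacetyl chloride | ClCC(Cl)=O | starting material
8 | (R)-4-benzyl-3-(chloroacetyl)-1,3-oxazolidin-2-one | ClCC(=O)N1C(=O)OC[C@H]1Cc1ccccc1 | intermediate
9 | (Z)-trichlorotitanium enolate of 8 | Cl/C=C(\O[Ti](Cl)(Cl)Cl)N1C(=O)OC[C@H]1Cc1ccccc1 | intermediate
10 | ring-opened O3-aryl oxocarbenium ion of 5, drawn as the zwitterion with the O4 phenoxide (tin-bound in the flask) | COc1cc(C=[O+]c2cc(/C=C/C(=O)N(C)OC)cc(OC)c2[O-])ccc1OC(=O)C(C)C | intermediate
11 | (4R)-4-benzyl-3-[(2S,3S)-2-chloro-3-(4-isobutyryloxy-3-methoxyphenyl)-3-{2-hydroxy-3-methoxy-5-[(E)-3-[methoxy(methyl)amino]-3-oxoprop-1-enyl]phenoxy}propanoyl]-1,3-oxazolidin-2-one (anti) | Cl[C@@H]([C@@H](Oc1cc(/C=C/C(=O)N(C)OC)cc(OC)c1O)c1ccc(OC(=O)C(C)C)c(OC)c1)C(=O)N1C(=O)OC[C@H]1Cc1ccccc1 | intermediate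
12 | trans-(2R,3S)-3-aryl-2,3-dihydro-1,4-benzodioxine-2-carbonyl imide of the (R)-auxiliary | COc1cc([C@@H]2Oc3cc(/C=C/C(=O)N(C)OC)cc(OC)c3O[C@H]2C(=O)N4C(=O)OC[C@H]4Cc5ccccc5)ccc1OC(=O)C(C)C | intermediate
13 | (7'S,8'S)-nocomtal | COc1cc([C@@H]2Oc3cc(/C=C/C=O)cc(OC)c3O[C@H]2CO)ccc1O | target

Total step count: 5. Longest linear sequence: 4 steps (1 → 3 → 5 → 12 → 13).

Steps most likely to fail

1. Step 4 (Proposed new method).
- What may go wrong: the O-aryl acetal may ionise too slowly for the enolate to survive. It may open at C7'–O3. Control at C7' may erode. The chloride 11 may lose the O3 aryloxide by elimination before it cyclises.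
- Fallback with known chemistry, setting out from 3 and 8 and returning at 13: the more acidic O4–H of catechol 3 is alkylated selectively with chloride 8 (NaHCO3, NaI, DMF) to the aryloxyacetyl imide F1. A boron-mediated Evans syn-aldol addition of F1 to aldehyde 4 (excess Bu2BOTf, Et3N, which also masks O3–H) gives the syn aldol F2, with C8' set by the same (R)-auxiliary. LiAlH4 under the conditions of step 5 gives the 8-O-4' triol enal F3. Catalytic p-TsOH in MeCN then ionises the p-hydroxybenzylic alcohol, and O3–H closes the dioxane under thermodynamic control to trans-13.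

2. Step 2.
- What may go wrong: removal of water may not overcome an unfavourable equilibrium for the electron-poor catechol. The hot acid may start hydroxyalkylation of the catechol ring or acyl transfer from the aryl ester.
- Fallback, setting out from 4 and returning at 5: aldehyde 4 is first converted with trimethyl orthoformate and catalytic acid in methanol into the dimethyl acetal F4. This is exchanged with catechol 3 under PPTS in toluene with continuous removal of methanol. The dioxole is then made by transacetalisation of a pre-activated electrophile at lower acidity instead of by dehydration.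

3. Step 5.
- What may go wrong: early collapse of the aluminium chelate would expose the enal to hydride. Conjugate reduction of the unsaturated amide or endocyclic attack on the oxazolidinone may compete.
- Fallback, setting out from 12 and returning at 13: the reductions are separated by reagent. Excess LiBH4/MeOH in THF at 0 °C removes the auxiliary and the aryl ester but leaves the amide, giving the phenol alcohol amide F5. DIBAL-H at −78 °C then reduces only the N-methoxy-N-methylamide to the enal 13.

Further compounds
F1 | step 4 | (R)-4-benzyl-3-({2-hydroxy-6-methoxy-4-[(E)-3-[methoxy(methyl)amino]-3-oxoprop-1-enyl]phenoxy}acetyl)-1,3-oxazolidin-2-one | COc1cc(/C=C/C(=O)N(C)OC)cc(O)c1OCC(=O)N1C(=O)OC[C@H]1Cc1ccccc1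
F2 | step 4 | (2R,3S)-syn aldol of F1 and 4 (2-aryloxy-3-hydroxy-3-arylpropanoyl imide) | COc1cc(/C=C/C(=O)N(C)OC)cc(O)c1O[C@H]([C@@H](O)c1ccc(OC(=O)C(C)C)c(OC)c1)C(=O)N1C(=O)OC[C@H]1Cc1ccccc1
F3 | step 4 | (7'S,8'S)-8-O-4' triol enal with free O3–H | COc1cc(/C=C/C=O)cc(O)c1O[C@H]([C@@H](O)c1ccc(O)c(OC)c1)CO
F4 | step 2 | 4-(dimethoxymethyl)-2-methoxyphenyl 2-methylpropanoate | COC(OC)c1ccc(OC(=O)C(C)C)c(OC)c1
F5 | step 5 | (7'S,8'S)-benzodioxane phenol alcohol with the N-methoxy-N-methylamide side chain | COc1cc([C@@H]2Oc3cc(/C=C/C(=O)N(C)OC)cc(OC)c3O[C@H]2CO)ccc1O
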